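## Retrosynthetic overview

- **Numbering of each C15 half:** C12=C1–C2(=O)–C3–C4–C5–C6–C7–C8(CH3)–C9. C9 is also bonded to C1, C4 and C10, and C10–C11(CH3)2–C5 completes the skeleton. Ring A = C1, C2, C3, C4, C9; ring B = C4 to C9; ring C = C4, C5, C11, C10, C9. Primed atoms belong to the half without the methylene group.
- **Dimer cut:** the target is opened at C3–C12' (Michael dimerisation, then protonation at C1') to two molecules of one alpha-methylene ketone, 24.
- **Ring A cut:** in 24, C12 goes back to a formaldehyde aldol at C1 and H4 to a dissolving-metal reduction. Ring A goes back to the aldol condensation (C3=C4) of an acetonyl ketone whose C1 was a bridgehead ester carbon.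
- **Feature the plan rests on:** rings B and C form a bicyclo[3.2.1]octane with C4 as the one-carbon bridge. With a ketone at C4, ring C is a 4,4-dimethylcyclopentanone whose alpha carbons C9 and C5 are tied by C8(CH3)–C7–C6, the carbon chain of crotonaldehyde. C9–C8 (Michael) and C5–C6 (aldol) are therefore cut together, and the one catalyst-set centre C8 is relayed to C9 and C5, later to C4, C3 and C1'.
- **Ring order:** C (purchased), B (step 2), A (step 9), then union of the two halves (step 13).

Key step: step 2

Assumption: centres that are erased later (C6 in 6 and 7, C4 in 9, C1 in 20 to 23) and the enol ether geometry of 15 are drawn as the isomer expected to prevail; the other isomer would converge on the same downstream compound.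

## Route

Step 1
Reactants: 1 3,3-dimethylcyclopentan-1-one; 2 dimethyl carbonate
Product: 3 methyl 4,4-dimethyl-2-oxocyclopentane-1-carboxylate
Conditions: NaH, (MeO)2CO, THF, reflux; then 1 M HCl, 0 °C
Reagents that add atoms: dimethyl carbonate (2), COC(=O)OC
Why: Claisen-type carbomethoxylation under equilibrating conditions is pulled forward by the stabilised sodium enolate of the product, and only the CH2 remote from the gem-dimethyl carbon (future C9) is acylated productively because the other alpha carbon (future C5) is neopentyl, while no lasting stereocentre arises since 3 is largely enolic.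

Step 2
Reactants: 3 methyl 4,4-dimethyl-2-oxocyclopentane-1-carboxylate; 4 (E)-but-2-enal
Product: 6 methyl (1S,2S,4R,5S)-4-hydroxy-2,6,6-trimethyl-8-oxobicyclo[3.2.1]octane-1-carboxylate, via Michael adduct keto aldehyde 5 (not isolated)
Conditions: (R)-2-[diphenyl(trimethylsilyloxy)methyl]pyrrolidine (15 mol %), PhCO2H (15 mol %), toluene, 0 °C to rt; then 1,8-diazabicyclo[5.4.0]undec-7-ene (20 mol %), rt
Reagents that add atoms: (E)-but-2-enal (4), C/C=C/C=O
Why: The amine and 4 condense to the E, s-trans iminium ion, the enol carbon C9 of 3 adds to its beta carbon C8 (Michael addition), hydrolysis of the enamine frees keto aldehyde 5, and the C4 ketone, which can enolise only toward C5 because C9 is now quaternary, adds through C5 to the C6 aldehyde once the amidine base is present. The closest known reaction type is the amine-catalysed Michael/intramolecular aldol annulation of cyclic beta-keto esters with enals, which delivers hydroxy-substituted bicyclo[3.2.1]octan-8-ones. Ring B closes by a 6-(enolendo)-exo-trig aldol, since both enolate carbons C4 and C5 lie in the new six-membered ring (along the C11–C10 path the same bond is a 7-(enolexo)-exo-trig closure), a favoured mode that is possible only when the C8–C7–C6 chain sits over ring C. C8 is set by the catalyst, whose CPh2(OSiMe3) group covers one face so that C9 bonds to the Si face of C8 and gives 8S (the S-configured amine would give 8R and hence the mirror-image series); C9 is set relative to C8 by a compact synclinal approach with the iminium carbon C6 over the enol oxygen on C4, H8 over ring C and the C8 methyl group pointing outward between ester and C10; C5 follows from C9 because the bridge can span only one face; C6 (hydroxyl drawn anti to C11) is not relied on. The selectivity that the step needs is this pairing of enol face and iminium face (C8 methyl anti to C10), and the substrate secures it through the flat hydrogen-bonded enol ester, which attracts the cationic terminus, and through the C11 methyl groups, one of which projects over each face of ring C and lets only H8 sit there. Toluene and the absence of alkoxide or methanol keep the strained C4–C9 bond of 6 from retro-Dieckmann cleavage.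

Step 3
Reactants: 6 methyl (1S,2S,4R,5S)-4-hydroxy-2,6,6-trimethyl-8-oxobicyclo[3.2.1]octane-1-carboxylate
Product: 7 methyl (1S,2S,4R,5S)-2,6,6-trimethyl-8-oxo-4-[(phenoxycarbonothioyl)oxy]bicyclo[3.2.1]octane-1-carboxylate
Conditions: PhOC(S)Cl, pyridine, 4-(dimethylamino)pyridine (cat.), CH2Cl2, 0 °C to rt
Reagents that add atoms: O-phenyl chlorothionoformate, S=C(Cl)Oc1ccccc1
Why: Thioacylation of the secondary alcohol with amine bases only (first half of a Barton–McCombie deoxygenation) never produces a free alkoxide, so retro-aldol opening and C4–C9 cleavage are avoided, beta-elimination toward C5 is impossible because C5 is a bridgehead, and no stereocentre changes.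

Step 4
Reactants: 7 methyl (1S,2S,4R,5S)-2,6,6-trimethyl-8-oxo-4-[(phenoxycarbonothioyl)oxy]bicyclo[3.2.1]octane-1-carboxylate
Product: 8 methyl (1S,2S,5R)-2,6,6-trimethyl-8-oxobicyclo[3.2.1]octane-1-carboxylate
Conditions: Bu3SnH (0.3 M), azobisisobutyronitrile (cat.), toluene, 90 °C
Reagents that add atoms: none
Why: In this Barton–McCombie radical deoxygenation the stannyl radical adds to sulfur, the C6–O bond fragments and the secondary C6 radical is trapped by concentrated Bu3SnH faster than it can undergo a 1,2-acyl shift through the C4 carbonyl, which erases C6 as a stereocentre so that both carbinol epimers converge.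

Step 5
Reactants: 8 methyl (1S,2S,5R)-2,6,6-trimethyl-8-oxobicyclo[3.2.1]octane-1-carboxylate
Product: 9 (1R,2S,5R,8R)-1-(hydroxymethyl)-2,6,6-trimethylbicyclo[3.2.1]octan-8-ol
Conditions: LiAlH4, THF, 0 °C to reflux; aq NaOH work-up
Reagents that add atoms: none
Why: Exhaustive hydride reduction takes the hindered bridgehead ester to the primary alcohol (C1) and the C4 ketone to a carbinol, with hydride expected from the C10–C11 side away from the axial C8 methyl group, and this centre is irrelevant because it is reoxidised in step 6, where any surviving C4 ketone also converges.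

Step 6
Reactants: 9 (1R,2S,5R,8R)-1-(hydroxymethyl)-2,6,6-trimethylbicyclo[3.2.1]octan-8-ol
Product: 10 (1R,2S,5R)-2,6,6-trimethyl-8-oxobicyclo[3.2.1]octane-1-carbaldehyde
Conditions: Dess–Martin periodinane (3 equiv), CH2Cl2, 0 °C to rt
Reagents that add atoms: none
Why: Dess–Martin oxidation converts both alcohols under neutral conditions, as required for a non-enolisable beta-keto aldehyde that bases would deformylate, and it erases the C4 carbinol centre.

Step 7
Reactants: 11 triphenylphosphine hydrobromide; 12 methyl vinyl ether
Product: 13 (1-methoxyethyl)triphenylphosphonium bromide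
Conditions: CH2Cl2, 0 °C to rt, sealed flask
Reagents that add atoms: methyl vinyl ether (12), COC=C
Why: Markovnikov protonation of the enol ether gives the methoxy-stabilised cation, which PPh3 traps in the known addition of phosphonium hydrohalides to enol ethers, and the racemic centre of the salt is lost in the ylide.

Step 8
Reactants: 10 (1R,2S,5R)-2,6,6-trimethyl-8-oxobicyclo[3.2.1]octane-1-carbaldehyde; 13 (1-methoxyethyl)triphenylphosphonium bromide
Product: 16 (1S,2S,5R)-2,6,6-trimethyl-1-(2-oxopropyl)bicyclo[3.2.1]octan-8-one, via methoxyethylidene ylide 14 (not isolated), via methyl enol ether 15 (not isolated)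
Conditions: 13, KN(SiMe3)2, THF, −78 to 0 °C; 10, −78 °C to rt; then 2 M HCl, rt
Reagents that add atoms: (1-methoxyethyl)triphenylphosphonium bromide (13), COC(C)[P+](c1ccccc1)(c1ccccc1)c1ccccc1.[Br-]; water, O
Why: The Wittig olefination with a non-stabilised alpha-methoxy ylide selects the aldehyde because both faces of the C4 ketone are screened (C8 methyl on one, C11 methyl on the other), 10 has no enolisable hydrogen to quench the ylide, and acid hydrolysis of either enol ether isomer gives the same methyl ketone, so the former ester carbon becomes the C1 methylene of an acetonyl group.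

Step 9
Reactants: 16 (1S,2S,5R)-2,6,6-trimethyl-1-(2-oxopropyl)bicyclo[3.2.1]octan-8-one
Product: 18 (1S,6R,9S)-9,11,11-trimethyltricyclo[4.3.2.0(1,5)]undec-4-en-3-one (C2 ketone; C3=C4), via tricyclic ketol 17 (not isolated)
Conditions: KOH (0.3 equiv), EtOH, 60 °C
Reagents that add atoms: none
Why: In this classical cyclopentenone annulation of a 1,4-diketone (intramolecular aldol condensation) the only productive enolate is that of the C3 methyl group, which reaches C4 from the C10–C11 side to give the ketol with rings A and C cis-fused, and E1cB loss of water gives a C3=C4 alkene of the bicyclo[3.3.0]oct-1-en-3-one type that is exocyclic to the bridged system.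

Step 10
Reactants: 18 (1S,6R,9S)-9,11,11-trimethyltricyclo[4.3.2.0(1,5)]undec-4-en-3-one
Product: 20 (1R,2S,6R,9S)-2-(hydroxymethyl)-9,11,11-trimethyltricyclo[4.3.2.0(1,5)]undec-4-en-3-one (CH2OH on C1), via lithium dienolate 19 (not isolated)
Conditions: LiN(iPr)2, THF, −78 to −40 °C; CH2O (gas, from cracked paraformaldehyde), −78 °C; AcOH
Reagents that add atoms: formaldehyde, C=O
Why: Deprotonation of the enone can occur only at C1 (C3 is vinylic and the gamma hydrogen on C5 sits at a bridgehead), and the cross-conjugated lithium dienolate undergoes aldol addition to monomeric formaldehyde from the C10 side, opposite the C8 methyl group, giving a C1 centre that is erased in step 12.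

Step 11
Reactants: 20 (1R,2S,6R,9S)-2-(hydroxymethyl)-9,11,11-trimethyltricyclo[4.3.2.0(1,5)]undec-4-en-3-one
Product: 22 (1S,2S,5S,6S,9S)-2-(hydroxymethyl)-9,11,11-trimethyltricyclo[4.3.2.0(1,5)]undecan-3-one, via dilithium alkoxide enolate 21 (not isolated)
Conditions: Li, NH3 (l)/THF, −78 °C; solid NH4Cl
Reagents that add atoms: none
Why: Dissolving-metal enone reduction protonates the beta carbon C4 so as to give the far less strained cis fusion of rings A and C (H4 on the C6–C8 side, 4S in the local numbering), the substrate hydroxyl supplies the proton and as a lithium alkoxide cannot be eliminated, and the C2–C3 enolate shields the ketone from over-reduction until the quench.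

Step 12
Reactants: 22 (1S,2S,5S,6S,9S)-2-(hydroxymethyl)-9,11,11-trimethyltricyclo[4.3.2.0(1,5)]undecan-3-one
Product: 24 (1S,5S,6S,9S)-9,11,11-trimethyl-2-methylidenetricyclo[4.3.2.0(1,5)]undecan-3-one (suberosenone), via mesylate 23 (not isolated)
Conditions: MsCl, Et3N, CH2Cl2, 0 °C; then 1,8-diazabicyclo[5.4.0]undec-7-ene, 0 °C
Reagents that add atoms: none
Why: Mesylation followed by E1cB elimination is the standard dehydration of an alpha-hydroxymethyl ketone to an alpha-methylene ketone, C1 becomes trigonal, and no other centre is touched because H4 is not acidic.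

Step 13
Reactants: 24 suberosenone (two molecules)
Product: 27 target, via lithium dienolate 25 (not isolated), via lithium enolate adduct 26 (not isolated)
Conditions: LiN(SiMe3)2 (1 equiv on the first half of 24), THF, −78 °C; second half of 24, −78 to −45 °C; AcOH/THF, −78 °C
Reagents that add atoms: none
Why: Michael addition of the only possible enolate of 24 (at C3, since C1 is trigonal and C9 quaternary) to the unhindered C12' methylene of a second molecule forms C3–C12' on the ring A face that carries H4, away from the C11 methyl group that roofs the concave face (3R, also the more stable epimer), further addition by the hindered enolate 26 is slow, and cold kinetic protonation of 26 from the C10' side, opposite the C8' methyl group, sets 1'S.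

## Compound list

1 | 3,3-dimethylcyclopentan-1-one | CC1(C)CCC(=O)C1 | starting material
2 | dimethyl carbonate | COC(=O)OC | starting material
3 | methyl 4,4-dimethyl-2-oxocyclopentane-1-carboxylate (keto/enol mixture, drawn as the enol) | COC(=O)C1=C(O)CC(C)(C)C1 | intermediate
4 | (E)-but-2-enal (crotonaldehyde) | C/C=C/C=O | starting material
5 | methyl (1S)-4,4-dimethyl-2-oxo-1-[(2S)-4-oxobutan-2-yl]cyclopentane-1-carboxylate | COC(=O)[C@]1(C(=O)CC(C)(C)C1)[C@@H](C)CC=O | intermediate
6 | methyl (1S,2S,4R,5S)-4-hydroxy-2,6,6-trimethyl-8-oxobicyclo[3.2.1]octane-1-carboxylate | COC(=O)[C@]12CC(C)(C)[C@H](C1=O)[C@H](O)C[C@@H]2C | intermediate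
7 | methyl (1S,2S,4R,5S)-2,6,6-trimethyl-8-oxo-4-[(phenoxycarbonothioyl)oxy]bicyclo[3.2.1]octane-1-carboxylate | COC(=O)[C@]12CC(C)(C)[C@H](C1=O)[C@H](OC(=S)Oc1ccccc1)C[C@@H]2C | intermediate
8 | methyl (1S,2S,5R)-2,6,6-trimethyl-8-oxobicyclo[3.2.1]octane-1-carboxylate | COC(=O)[C@]12CC(C)(C)[C@H](C1=O)CC[C@@H]2C | intermediate
9 | (1R,2S,5R,8R)-1-(hydroxymethyl)-2,6,6-trimethylbicyclo[3.2.1]octan-8-ol | OC[C@]12CC(C)(C)[C@H]([C@H]1O)CC[C@@H]2C | intermediate
10 | (1R,2S,5R)-2,6,6-trimethyl-8-oxobicyclo[3.2.1]octane-1-carbaldehyde | O=C[C@]12CC(C)(C)[C@H](C1=O)CC[C@@H]2C | intermediate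
11 | triphenylphosphine hydrobromide | [Br-].[PH+](c1ccccc1)(c1ccccc1)c1ccccc1 | starting material
12 | methyl vinyl ether | COC=C | starting material
13 | (1-methoxyethyl)triphenylphosphonium bromide (racemic) | COC(C)[P+](c1ccccc1)(c1ccccc1)c1ccccc1.[Br-] | intermediate
14 | (1-methoxyethylidene)triphenylphosphorane | COC(C)=P(c1ccccc1)(c1ccccc1)c1ccccc1 | intermediate
15 | (1R,2S,5R)-1-[(1E)-2-methoxyprop-1-en-1-yl]-2,6,6-trimethylbicyclo[3.2.1]octan-8-one | CO/C(C)=C/[C@]12CC(C)(C)[C@H](C1=O)CC[C@@H]2C | intermediate
16 | (1S,2S,5R)-2,6,6-trimethyl-1-(2-oxopropyl)bicyclo[3.2.1]octan-8-one | CC(=O)C[C@]12CC(C)(C)[C@H](C1=O)CC[C@@H]2C | intermediate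
17 | (1S,5R,6R,9S)-5-hydroxy-9,11,11-trimethyltricyclo[4.3.2.0(1,5)]undecan-3-one (OH on C4, on the C6–C8 side) | O=C1C[C@@]2(O)[C@@H]3CC[C@H](C)[C@@]2(C1)CC3(C)C | intermediate
18 | (1S,6R,9S)-9,11,11-trimethyltricyclo[4.3.2.0(1,5)]undec-4-en-3-one | C1C(=O)C=C2[C@@H]3CC[C@H](C)[C@]12CC3(C)C | intermediate
19 | lithium dienolate of 18 (C1=C2–O, C3=C4) | C1=C([O-])C=C2[C@@H]3CC[C@H](C)[C@]12CC3(C)C.[Li+] | intermediate
20 | (1R,2S,6R,9S)-2-(hydroxymethyl)-9,11,11-trimethyltricyclo[4.3.2.0(1,5)]undec-4-en-3-one (CH2OH on the C10 side) | OC[C@H]1C(=O)C=C2[C@@H]3CC[C@H](C)[C@]12CC3(C)C | intermediate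
21 | dilithium salt: C12 alkoxide and C2–C3 enolate of 22 | [Li+].[Li+].[O-]C[C@H]1C([O-])=C[C@H]2[C@@H]3CC[C@H](C)[C@]12CC3(C)C | intermediate
22 | (1S,2S,5S,6S,9S)-2-(hydroxymethyl)-9,11,11-trimethyltricyclo[4.3.2.0(1,5)]undecan-3-one | OC[C@H]1C(=O)C[C@H]2[C@@H]3CC[C@H](C)[C@]12CC3(C)C | intermediate
23 | methanesulfonate of 22 | CS(=O)(=O)OC[C@H]1C(=O)C[C@H]2[C@@H]3CC[C@H](C)[C@]12CC3(C)C | intermediate
24 | suberosenone, (1S,5S,6S,9S)-9,11,11-trimethyl-2-methylidenetricyclo[4.3.2.0(1,5)]undecan-3-one | C=C1C(=O)C[C@H]2[C@@H]3CC[C@H](C)[C@]12CC3(C)C | intermediate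
25 | lithium dienolate of 24 (C12=C1, C2–O, C2=C3) | C=C1C([O-])=C[C@H]2[C@@H]3CC[C@H](C)[C@]12CC3(C)C.[Li+] | intermediate
26 | lithium C1'=C2' enolate of the target | C=C1C(=O)[C@H](CC2=C([O-])C[C@H]3[C@@H]4CC[C@H](C)[C@]23CC4(C)C)[C@H]2[C@@H]3CC[C@H](C)[C@]12CC3(C)C.[Li+] | intermediate
27 | target (local numbering 3R,4R,5S,8S,9S,1'S,4'S,5'S,8'S,9'S) | C=C1C(=O)[C@H](C[C@@H]2C(=O)C[C@H]3[C@@H]4CC[C@H](C)[C@]23CC4(C)C)[C@H]2[C@@H]3CC[C@H](C)[C@]12CC3(C)C | target

## Step count

Total step count: 13. Longest linear sequence: 12 steps (steps 1 to 6 and 8 to 13, from 1); step 7 is a one-step side branch.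

## Three steps most likely to fail

**Step 2.** The enol face may pair weakly with the open iminium face, which would erode the C8/C9 relationship. Aldol closure at the neopentyl C5 may also be slow.

The fallback sets out from 3 and comes back at 5. The C9–C8 bond is made instead by branched-selective allylic alkylation of 3 with methyl (E)-but-2-en-1-yl carbonate. The conditions are [Ir(cod)Cl]2, a binaphthol-derived bis(1-phenylethyl)amine phosphoramidite (the ligand antipode chosen for the 8S,9S series), 1,5,7-triazabicyclo[4.4.0]dec-5-ene and LiBr in THF. This reaction type is known to install vicinal quaternary and tertiary centres on cyclic beta-keto esters with the catalyst controlling both. It should give methyl (1S)-1-[(2S)-but-3-en-2-yl]-4,4-dimethyl-2-oxocyclopentane-1-carboxylate F1.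

Hydroboration of the terminal alkene with 9-borabicyclo[3.3.1]nonane and oxidation with NaBO3 should give methyl (1S)-1-[(2S)-4-hydroxybutan-2-yl]-4,4-dimethyl-2-oxocyclopentane-1-carboxylate F2. Dess–Martin oxidation of that alcohol gives 5. 1,8-Diazabicyclo[5.4.0]undec-7-ene in toluene then closes 5 to 6 as in step 2.

**Step 13.** Protons may shuffle between enolates, which would epimerise C1'; this centre appears to be set against the thermodynamic preference because C12' lies next to the C8' methyl group. Michael addition may also continue onto the methylene ketone that remains in the product, giving oligomers.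

The fallback sets out from 24 and comes back at 27. Half of 24 is converted with tert-butyldimethylsilyl triflate and Et3N (CH2Cl2, −78 to 0 °C) into the tert-butyldimethylsilyl dienol ether of 24 F6. Mukaiyama–Michael addition of this donor to the other half of 24 is run under HN(SO2CF3)2 catalysis (CH2Cl2, −78 °C). With silyl transfer it should give the C2' tert-butyldimethylsilyl enol ether of the target F7. Cold protodesilylation with HF·pyridine then protonates C1' from the C10' side and gives 27. No strong base is present at any point.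

**Step 8.** The branched ylide may attack the neopentyl aldehyde slowly, and the formyl group may be lost by nucleophilic cleavage in competition.

The fallback sets out from 10 and comes back at 16. The slimmer ylide from (methoxymethyl)triphenylphosphonium chloride and KN(SiMe3)2 should give (1R,2S,5R)-1-[(E)-2-methoxyethenyl]-2,6,6-trimethylbicyclo[3.2.1]octan-8-one F3. Aqueous HCl in THF hydrolyses it to 2-[(1S,2S,5R)-2,6,6-trimethyl-8-oxobicyclo[3.2.1]octan-1-yl]acetaldehyde F4. MeMgBr at −78 °C adds only to the aldehyde and gives (1S,2S,5R)-1-(2-hydroxypropyl)-2,6,6-trimethylbicyclo[3.2.1]octan-8-one F5 as both carbinol epimers. Dess–Martin oxidation of these gives 16.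

## Further compounds

F1 | step 2 | methyl (1S)-1-[(2S)-but-3-en-2-yl]-4,4-dimethyl-2-oxocyclopentane-1-carboxylate | COC(=O)[C@]1(C(=O)CC(C)(C)C1)[C@@H](C)C=C
F2 | step 2 | methyl (1S)-1-[(2S)-4-hydroxybutan-2-yl]-4,4-dimethyl-2-oxocyclopentane-1-carboxylate | COC(=O)[C@]1(C(=O)CC(C)(C)C1)[C@@H](C)CCO
F3 | step 8 | (1R,2S,5R)-1-[(E)-2-methoxyethenyl]-2,6,6-trimethylbicyclo[3.2.1]octan-8-one | CO/C=C/[C@]12CC(C)(C)[C@H](C1=O)CC[C@@H]2C
F4 | step 8 | 2-[(1S,2S,5R)-2,6,6-trimethyl-8-oxobicyclo[3.2.1]octan-1-yl]acetaldehyde | O=CC[C@]12CC(C)(C)[C@H](C1=O)CC[C@@H]2C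
F5 | step 8 | (1S,2S,5R)-1-(2-hydroxypropyl)-2,6,6-trimethylbicyclo[3.2.1]octan-8-one (both carbinol epimers) | CC(O)C[C@]12CC(C)(C)[C@H](C1=O)CC[C@@H]2C
F6 | step 13 | tert-butyldimethylsilyl dienol ether of 24 | C=C1C(O[Si](C)(C)C(C)(C)C)=C[C@H]2[C@@H]3CC[C@H](C)[C@]12CC3(C)C
F7 | step 13 | C2' tert-butyldimethylsilyl enol ether of the target | C=C1C(=O)[C@H](CC2=C(O[Si](C)(C)C(C)(C)C)C[C@H]3[C@@H]4CC[C@H](C)[C@]23CC4(C)C)[C@H]2[C@@H]3CC[C@H](C)[C@]12CC3(C)C
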